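**Retrosynthetic overview**
- The single ring of the target (2-heptadecyl-6-methoxy-1,4-benzoquinone) carries oxygen at C2 (OMe) and C4 (C=O) in a meta relation and the heptadecyl chain at C6. This is the 1,3,5-pattern of a 5-alkylresorcinol, that is, a stearoyl-primed tetraketide. Only the C1 oxygen is foreign, and it is added last by para-oxidation of 3-heptadecyl-5-methoxyphenol.
- The monomethyl ether is traced to 2-heptadecyl-4,6-dihydroxybenzoic acid. Its carboxyl (on C5 in quinone numbering) limits methylation to one hydroxyl and is then lost as CO2.
- Key disconnection: ring bond C5–C6 (C1–C2 of the benzoic acid), made by intramolecular aldol condensation and aromatisation of 3,5,7-trioxotetracosanoic acid (chain C2 onto the C7 ketone). This is the only ring closure of the route.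
- The triketo acid is cut at C1–C2 (CO2 onto the trianion of tricosane-2,4,6-trione) and at C6–C7 (acetylacetone dianion acylated by methyl stearate).

Key step: step 3

Remark: the target has no stereocentre and no stereogenic double bond, so it is achiral and no enantiocontrol is needed. The stereocentres of the cyclic aldol intermediate in the key step are transient and vanish on aromatisation.

**Step 1**
Reactants: 1 methyl stearate (methyl octadecanoate); 2 acetylacetone (pentane-2,4-dione)
Product: 4 tricosane-2,4,6-trione, via dilithioacetylacetone 3 (not isolated)
Conditions: 2 (2.2 equiv), LDA (4.4 equiv, commercial solution), THF, 0 °C; then 1 (1.0 equiv), 0 °C to rt; cold 2 M HCl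
Reagents that add atoms: lithium diisopropylamide, [Li+].CC(C)[N-]C(C)C (supplies only the lithium of intermediate 3; no atom of it remains in 4)
Why: Twofold deprotonation makes the terminal carbon of 3 the most basic and least hindered nucleophile, so it alone attacks the ester carbonyl of 1 (Claisen-type terminal C-acylation of a β-diketone 1,3-dianion), while the second equivalent of 3 deprotonates the more acidic triketone as it forms.

**Step 2**
Reactants: 4 tricosane-2,4,6-trione
Product: 6 3,5,7-trioxotetracosanoic acid, via trilithio trianion 5 (not isolated)
Conditions: LDA (3.5 equiv), THF, 0 °C; then dry CO2 (excess), −78 to 0 °C; cold 1 M HCl at 0 °C, extract, use at once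
Reagents that add atoms: carbon dioxide, O=C=O; lithium diisopropylamide, [Li+].CC(C)[N-]C(C)C (lithium of intermediate 5 only)
Why: The third and least stabilised carbanion of 5 sits at the primary C1 methyl (favoured kinetically over the C7 methylene of the chain) and is the only site basic enough to add to CO2, so carboxylation is terminal (C-carboxylation of a 1,3,5-triketone trianion), and cold acidification spares the β-keto acid from loss of CO2.

**Step 3**
Reactants: 6 3,5,7-trioxotetracosanoic acid
Product: 8 2-heptadecyl-4,6-dihydroxybenzoic acid, via cyclic aldol 7 (not isolated)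
Conditions: 1 M aq. KOH (5 equiv), THF, 0 °C to rt, Ar; then cold 2 M HCl to pH 2, isolate below 25 °C
Reagents that add atoms: none
Why: In dilute hydroxide 6 exists as a carboxylate/enolate polyanion in which the C4 and C6 methylenes (each between two ketones) are the more acidic sites but have no productive outlet (only four-membered closures), so the reaction drains through the less populated C2 enolate of the β-keto carboxylate, which adds to the C7 ketone and forms the C2–C7 bond (C1–C2 of the benzoic acid, ring bond C5–C6 of the final quinone). The closest known reaction type is the biomimetic intramolecular aldol condensation of 3,5,7-triketo acids (and of their 4-hydroxy-2-pyrone lactones) to 6-substituted 2,4-dihydroxybenzoic acids in aqueous alkali. The one ring closes in the 6-(enolendo)-exo-trig mode, because the C2=C3 enolate double bond lies inside the new ring and the C7 carbonyl oxygen outside it. β-Elimination of the tertiary hydroxyl of aldol 7 and enolisation of the C3 and C5 carbonyls then give the aromatic ring irreversibly, which pulls the reversible aldol equilibrium forward; the two transient stereocentres of 7 form without control and are erased, so no stereocentre has to be set. The selectivity needed is aldol (C2 onto C7) over Claisen closure (C6 onto C1), over O-lactonisation to a pyrone, and over decarboxylation or retro-Claisen cleavage; it is secured by keeping C1 as an ionised carboxylate, which is no acyl acceptor and does not lose CO2, and by using dilute base at or below room temperature under argon.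

**Step 4**
Reactants: 8 2-heptadecyl-4,6-dihydroxybenzoic acid
Product: 9 methyl 2-heptadecyl-6-hydroxy-4-methoxybenzoate
Conditions: Me2SO4 (2.1 equiv), K2CO3 (2.5 equiv), acetone, rt then 50 °C
Reagents that add atoms: dimethyl sulfate, COS(=O)(=O)OC
Why: Carbonate ionises the carboxyl and the 4-OH (para to the carbonyl, the more acidic and unchelated phenol) and both are O-methylated by SN2 attack on dimethyl sulfate (Williamson-type alkylation), whereas the 6-OH stays locked in a six-membered hydrogen bond to the ester carbonyl and is left untouched when the reagent is limited to two equivalents.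

**Step 5**
Reactants: 9 methyl 2-heptadecyl-6-hydroxy-4-methoxybenzoate
Product: 10 2-heptadecyl-6-hydroxy-4-methoxybenzoic acid
Conditions: KOH (10 equiv), DMSO/H2O 4:1, 90 °C; cool, cold 2 M HCl to pH 2
Reagents that add atoms: potassium hydroxide, [K+].[OH-]
Why: Hydroxide in hot aqueous DMSO overcomes the di-ortho hindrance and hydrogen-bond deactivation of the ester (BAc2 saponification), and the aryl methyl ether and the alkyl chain are inert to base.

**Step 6**
Reactants: 10 2-heptadecyl-6-hydroxy-4-methoxybenzoic acid
Product: 11 3-heptadecyl-5-methoxyphenol
Conditions: Cu powder (cat.), quinoline, 180 °C, N2; dilute HCl wash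
Reagents that add atoms: none
Why: An ortho-hydroxy, para-methoxy benzoic acid is readily protonated at the carboxyl-bearing carbon, and the flanking heptadecyl and hydroxyl groups twist the carboxyl out of conjugation, so CO2 is lost on heating (thermal protodecarboxylation of an electron-rich salicylic acid, assisted by copper in quinoline).

**Step 7**
Reactants: 11 3-heptadecyl-5-methoxyphenol
Product: 12 2-heptadecyl-6-methoxy-1,4-benzoquinone (target)
Conditions: (KSO3)2NO (2.5 equiv), aq. KH2PO4, Aliquat 336 (cat.), CH2Cl2/H2O, rt
Reagents that add atoms: potassium nitrosodisulfonate (Fremy's salt), [K+].[K+].[O]N(S(=O)(=O)[O-])S(=O)(=O)[O-]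
Why: Teuber oxidation, in which one nitrosodisulfonate radical abstracts the phenolic hydrogen, a second couples with the phenoxyl radical at the unsubstituted para carbon (between the heptadecyl and methoxy groups), and loss of imidodisulfonate from the adduct delivers the p-quinone; the conversion is well established for 5-alkyl-3-methoxyphenols, and the phase-transfer salt carries the oxidant to the lipophilic substrate.

**Compound list**
1 | methyl stearate (methyl octadecanoate) | CCCCCCCCCCCCCCCCCC(=O)OC | starting material
2 | acetylacetone (pentane-2,4-dione) | CC(=O)CC(C)=O | starting material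
3 | dilithioacetylacetone (dilithium 2,4-dioxopentane-1,3-diide) | [Li+].[Li+].[CH2-]C(=O)[CH-]C(C)=O | intermediate (not isolated)
4 | tricosane-2,4,6-trione | CCCCCCCCCCCCCCCCCC(=O)CC(=O)CC(C)=O | intermediate
5 | trilithio trianion of 4 (trilithium 2,4,6-trioxotricosane-1,3,5-triide) | [Li+].[Li+].[Li+].CCCCCCCCCCCCCCCCCC(=O)[CH-]C(=O)[CH-]C(=O)[CH2-] | intermediate (not isolated)
6 | 3,5,7-trioxotetracosanoic acid | CCCCCCCCCCCCCCCCCC(=O)CC(=O)CC(=O)CC(=O)O | intermediate
7 | cyclic aldol, 2-heptadecyl-2-hydroxy-4,6-dioxocyclohexane-1-carboxylic acid (racemic mixture of diastereomers, configuration not controlled) | CCCCCCCCCCCCCCCCCC1(O)CC(=O)CC(=O)C1C(=O)O | intermediate (not isolated)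
8 | 2-heptadecyl-4,6-dihydroxybenzoic acid | CCCCCCCCCCCCCCCCCc1cc(O)cc(O)c1C(=O)O | intermediate
9 | methyl 2-heptadecyl-6-hydroxy-4-methoxybenzoate | CCCCCCCCCCCCCCCCCc1cc(OC)cc(O)c1C(=O)OC | intermediate
10 | 2-heptadecyl-6-hydroxy-4-methoxybenzoic acid | CCCCCCCCCCCCCCCCCc1cc(OC)cc(O)c1C(=O)O | intermediate
11 | 3-heptadecyl-5-methoxyphenol | CCCCCCCCCCCCCCCCCc1cc(O)cc(OC)c1 | intermediate
12 | 2-heptadecyl-6-methoxy-1,4-benzoquinone (achiral) | CCCCCCCCCCCCCCCCCC1=CC(=O)C=C(OC)C1=O | target

**Total step count:** 7
**Longest linear sequence:** 7 steps (from 1 and 2 to 12)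

**Steps most likely to fail**

Step 3 (key step). Loss of CO2 from the β-keto acid, lactonisation to the 4-hydroxy-2-pyrone, or retro-Claisen cleavage of the chain may outrun the ring closure, because the C7 acceptor is largely masked as a diketone enolate. The fallback builds the same ring by a Michael–Dieckmann sequence; it sets out from 1 and comes back at 9.
- DIBAL-H reduction of 1 at −78 °C should give octadecanal F1.
- Wittig olefination with 1-(triphenylphosphoranylidene)propan-2-one should give (E)-henicos-3-en-2-one F2.
- Dimethyl malonate and NaOMe in refluxing MeOH should add in Michael fashion to give dimethyl 2-(2-oxohenicosan-4-yl)propanedioate F3 (not isolated).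
- F3 should close by Dieckmann-type condensation of the methyl ketone onto one ester to give methyl 6-heptadecyl-2,4-dioxocyclohexane-1-carboxylate F4.
- Br2 in DMF (0 °C to rt) should dehydrogenate F4 to methyl 2-heptadecyl-4,6-dihydroxybenzoate F5.
- One equivalent of Me2SO4 with K2CO3 in acetone should methylate the unchelated 4-OH of F5 and give 9.

Step 2. The third deprotonation may be incomplete or may occur at the C7 methylene of the chain, so that carboxylation goes to the wrong end or fails, and the β-keto acid may lose CO2 during acidic work-up. The fallback sets out from 1 and comes back at 6; it replaces steps 1 and 2.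
- Commercial 4-hydroxy-6-methyl-2H-pyran-2-one (triacetic acid lactone) already holds the carboxyl carbon as its lactone carbonyl. It is converted into its dianion with LDA in THF (−78 to 0 °C, two equivalents of dianion per ester).
- C-acylation at the 6-methyl by 1 should give 4-hydroxy-6-(2-oxononadecyl)-2H-pyran-2-one F6, a stable lactone form of the triketo acid.
- Aqueous KOH should open the lactone to the potassium salt of 6 in the flask, which then cyclises to 8 under the conditions of step 3.

Step 7. Poor contact between the aqueous radical anion and the waxy phenol may stall the oxidation, and ortho attack or coupling of phenoxyl radicals may compete with para oxygenation. The fallback sets out from 11 and comes back at 12.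
- MeI and K2CO3 should give 1-heptadecyl-3,5-dimethoxybenzene F7.
- Vilsmeier–Haack formylation (POCl3, DMF), para to one methoxy and ortho to the chain, should give 2-heptadecyl-4,6-dimethoxybenzaldehyde F8.
- Baeyer–Villiger (Dakin-type) oxidation with mCPBA should give 2-heptadecyl-4,6-dimethoxyphenyl formate F9.
- Aqueous NaOH followed by acidification should give 2-heptadecyl-4,6-dimethoxyphenol F10.
- Ceric ammonium nitrate in aqueous MeCN at 0 °C should oxidise F10 with loss of the para-methyl ether to give 12.

**Further compounds**
F1 | step 3 | octadecanal | CCCCCCCCCCCCCCCCCC=O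
F2 | step 3 | (E)-henicos-3-en-2-one | CCCCCCCCCCCCCCCCC/C=C/C(C)=O
F3 | step 3 | dimethyl 2-(2-oxohenicosan-4-yl)propanedioate (racemic) | CCCCCCCCCCCCCCCCCC(CC(C)=O)C(C(=O)OC)C(=O)OC
F4 | step 3 | methyl 6-heptadecyl-2,4-dioxocyclohexane-1-carboxylate (racemic, configuration erased on aromatisation) | CCCCCCCCCCCCCCCCCC1CC(=O)CC(=O)C1C(=O)OC
F5 | step 3 | methyl 2-heptadecyl-4,6-dihydroxybenzoate | CCCCCCCCCCCCCCCCCc1cc(O)cc(O)c1C(=O)OC
F6 | step 2 | 4-hydroxy-6-(2-oxononadecyl)-2H-pyran-2-one | CCCCCCCCCCCCCCCCCC(=O)CC1=CC(O)=CC(=O)O1
F7 | step 7 | 1-heptadecyl-3,5-dimethoxybenzene | CCCCCCCCCCCCCCCCCc1cc(OC)cc(OC)c1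
F8 | step 7 | 2-heptadecyl-4,6-dimethoxybenzaldehyde | CCCCCCCCCCCCCCCCCc1cc(OC)cc(OC)c1C=O
F9 | step 7 | 2-heptadecyl-4,6-dimethoxyphenyl formate | CCCCCCCCCCCCCCCCCc1cc(OC)cc(OC)c1OC=O
F10 | step 7 | 2-heptadecyl-4,6-dimethoxyphenol | CCCCCCCCCCCCCCCCCc1cc(OC)cc(OC)c1O
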